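**Plan**
- Retrosynthesis: the hydroxy-methoxy-quinone goes back to a 2,3,5,6-tetramethoxyphenyl group; C1 and C7 (drimane numbering) are given carbonyl groups; ring B is then cut at C5–C6 and C9–C10, and the acyclic piece at C9–CH2Ar and Ar–CH2.
- Enabling feature: with a carbonyl at C1, ring A (C1–C5, C10; gem-dimethyl C4) is a 4,4-dimethylcyclohex-2-enone with β-carbon C5 and α-carbon C10. The C6–C9 unit of ring B, with C7 as a ketone, can therefore be laid across C5=C10 as a dienolate whose far carbon C9 already carries the methyl and the arylmethyl arm.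
- Forward: arene → benzylzinc → Negishi coupling with the (Z)-enol triflate of 3-methylpentane-2,4-dione → tetrasubstituted enone; ring B is closed onto preformed ring A in step 5.
- Then: C1 is deoxygenated, the Δ5 alkene is introduced through the 7-ketone, C7 is deoxygenated, and the arene is oxidised and mono-hydrolysed.
- Stereochemistry: a lithium-bound chiral diether fixes C5 in the first Michael addition; C9 follows from the enone geometry and the mode of closure relative to C5; C10 and C8 are equilibrated to the trans-fused dione with equatorial C8 methyl; C5 is erased when the alkene is made.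

Key step: step 5

Conventions: Ar = 2,3,5,6-tetramethoxyphenyl; decalins carry drimane numbering, and α/β refer to the usual terpenoid drawing (C10 at the top ring fusion, β towards the viewer).
Assumption: the sense of induction of the diether ligand cannot be predicted with confidence; a model addition would settle the choice of enantiomer.

Step 1
Reactants: 1 1,2,4,5-tetramethoxybenzene
Product: 3 (2,3,5,6-tetramethoxyphenyl)methanol, via aryllithium 2 (not isolated)
Conditions: n-BuLi, THF, 0 °C; (CH2O)n, 0 → 25 °C; aq. NH4Cl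
Reagents that add atoms: paraformaldehyde (formaldehyde), C=O
Why: Directed ortho-lithiation takes place at the ring position flanked by two methoxy groups, and the aryllithium adds to formaldehyde (hydroxymethylation).

Step 2
Reactants: 3 (2,3,5,6-tetramethoxyphenyl)methanol
Product: 4 3-(chloromethyl)-1,2,4,5-tetramethoxybenzene
Conditions: SOCl2, CH2Cl2, 0 °C
Reagents that add atoms: thionyl chloride, O=S(Cl)Cl
Why: Chlorodehydroxylation of an electron-rich benzylic alcohol with thionyl chloride is fast at 0 °C and gives the chloride needed for clean zinc insertion.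

Step 3
Reactants: 5 3-methylpentane-2,4-dione
Product: 6 (Z)-3-methyl-4-oxopent-2-en-2-yl trifluoromethanesulfonate
Conditions: Tf2O, aq. LiOH, toluene, 5 °C
Reagents that add atoms: trifluoromethanesulfonic anhydride, O=S(=O)(OS(=O)(=O)C(F)(F)F)C(F)(F)F
Why: O-sulfonylation of the lithium-chelated (U-shaped) enolate of the symmetric β-diketone should place the triflate cis to the remaining acetyl group (stereoselective enol triflate formation), which fixes the alkene geometry.

Step 4
Reactants: 4 3-(chloromethyl)-1,2,4,5-tetramethoxybenzene; 6 (Z)-3-methyl-4-oxopent-2-en-2-yl trifluoromethanesulfonate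
Product: 8 (Z)-3,4-dimethyl-5-(2,3,5,6-tetramethoxyphenyl)pent-3-en-2-one, via benzylzinc chloride 7 (not isolated)
Conditions: Zn dust, LiCl, THF, 25 °C; then 6, Pd(PPh3)4 (5 mol %), THF, 50 °C
Reagents that add atoms: none
Why: LiCl-promoted zinc insertion into the benzylic chloride and Negishi cross-coupling with the β-triflyloxy enone proceed with retention of alkene geometry, so the arylmethyl group ends up cis to the acetyl group.

Step 5
Reactants: 8 (Z)-3,4-dimethyl-5-(2,3,5,6-tetramethoxyphenyl)pent-3-en-2-one; 9 4,4-dimethylcyclohex-2-en-1-one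
Product: 12 (5S,8R,9R,10R)-4,4,8β,9β-tetramethyl-9α-(2,3,5,6-tetramethoxybenzyl)-5β-H/10α-H-decalin-1,7-dione, via lithium dienolate 10 (not isolated), via cis-fused 10-epi-dione 11 (not isolated)
Conditions: LDA, threo-1,2-dimethoxy-1,2-diphenylethane (1.5 equiv, used as whichever enantiomer delivers 5S), toluene, −78 °C; 9, −78 → 0 °C; then MeOH, NaOMe (cat.), 25 °C; aq. NH4Cl
Reagents that add atoms: none
Why: Proposed new method: LDA removes an acetyl proton of 8 to give the cross-conjugated lithium dienolate 10, which adds through C6 to the β-carbon C5 of 9, and the regiodefined ring-A enolate then adds through C10 to the enone β-carbon C9, so that the C5–C6 and C9–C10 bonds form in one anionic Michael–Michael sequence. The closest known reactions are the racemic double Michael annulation of kinetic enone dienolates with cyclic enones and the chiral-diether-controlled conjugate addition of lithium ester enolates to enoates; their combination on a ketone dienolate and a cyclohexenone is untested. Ring B closes by a 6-endo-trig Michael addition, which should tolerate the fully substituted terminus because it is stepwise and intramolecular. C5 (S) is to be set by the C2-symmetric diether bound to lithium in a closed transition state that also holds the enone carbonyl; C9 (R) follows from the (Z)-geometry of 8 and a boat-like exo closure on the ring-A face anti to the axial C4 methyl, which leaves the C9 methyl cis to H5 and H10 and the arylmethyl group cis to C1 and C4 (11); NaOMe then epimerises C10 and C8 by enolisation to the trans ring fusion with equatorial arylmethyl and equatorial C8 methyl (12). The step needs conjugate rather than carbonyl addition, α′- rather than γ-deprotonation of 8 and closure faster than enolate equilibration; the kinetic base at −78 °C, the hindered carbonyl of 9 and the proximity of C10 to C9 are expected to secure these.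

Step 6
Reactants: 12 (5S,8R,9R,10R)-4,4,8β,9β-tetramethyl-9α-(2,3,5,6-tetramethoxybenzyl)-5β-H/10α-H-decalin-1,7-dione
Product: 13 7,7-(ethylenedioxy)-4,4,8β,9β-tetramethyl-9α-(2,3,5,6-tetramethoxybenzyl)-5β-H/10α-H-decalin-1-one
Conditions: HOCH2CH2OH, TsOH·H2O (cat.), benzene, reflux, Dean–Stark
Reagents that add atoms: ethane-1,2-diol, OCCO
Why: Chemoselective ketalisation is expected at C7, because a tetrahedral C1 would put both oxygen atoms in syn-pentane contact with the two C9 substituents whereas the C7 dioxolane suffers only one 1,3-diaxial O/CH3 contact.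

Step 7
Reactants: 13 7,7-(ethylenedioxy)-4,4,8β,9β-tetramethyl-9α-(2,3,5,6-tetramethoxybenzyl)-5β-H/10α-H-decalin-1-one
Product: 15 7,7-(ethylenedioxy)-4,4,8β,9β-tetramethyl-9α-(2,3,5,6-tetramethoxybenzyl)-5β-H/10α-H-decalin, via C1 hydrazone 14 (not isolated)
Conditions: N2H4·H2O, KOH, diethylene glycol, 130 → 200 °C
Reagents that add atoms: none
Why: The Huang-Minlon form of the Wolff–Kishner reduction removes the hindered C1 carbonyl through its planar hydrazone, the dioxolane and the aryl ethers are base-stable, and C10 should keep the trans ring fusion established in step 5.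

Step 8
Reactants: 15 7,7-(ethylenedioxy)-4,4,8β,9β-tetramethyl-9α-(2,3,5,6-tetramethoxybenzyl)-5β-H/10α-H-decalin
Product: 16 4,4,8β,9β-tetramethyl-9α-(2,3,5,6-tetramethoxybenzyl)-5β-H/10α-H-decalin-7-one
Conditions: 2 M HCl, THF, 25 °C
Reagents that add atoms: water, O
Why: Acid-catalysed ketal hydrolysis returns the C7 ketone, and any enolisation towards C8 leads back to the equatorial methyl group.

Step 9
Reactants: 16 4,4,8β,9β-tetramethyl-9α-(2,3,5,6-tetramethoxybenzyl)-5β-H/10α-H-decalin-7-one
Product: 17 7-(trimethylsilyloxy)-4,4,8β,9β-tetramethyl-9α-(2,3,5,6-tetramethoxybenzyl)-5β-H/10α-H-octal-6-ene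
Conditions: LDA, TMSCl, THF, −78 °C (internal quench)
Reagents that add atoms: chlorotrimethylsilane, C[Si](C)(C)Cl
Why: Kinetic deprotonation should occur at the C6 methylene and not at the C8 methine shielded by quaternary C9, and silylation fixes the Δ6 enol ether (regioselective kinetic enol silane formation).

Step 10
Reactants: 17 7-(trimethylsilyloxy)-4,4,8β,9β-tetramethyl-9α-(2,3,5,6-tetramethoxybenzyl)-5β-H/10α-H-octal-6-ene
Product: 18 4,4,8β,9β-tetramethyl-9α-(2,3,5,6-tetramethoxybenzyl)-10α-H-octal-5-en-7-one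
Conditions: Pd(OAc)2 (1.1 equiv), MeCN, 25 °C
Reagents that add atoms: none
Why: In this Saegusa–Ito oxidation the palladium enolate bound at C6 has only the C5 hydrogen available for β-hydride elimination, which gives the Δ5-7-enone and erases the C5 stereocentre.

Step 11
Reactants: 18 4,4,8β,9β-tetramethyl-9α-(2,3,5,6-tetramethoxybenzyl)-10α-H-octal-5-en-7-one
Product: 19 3-{[(8S,9R,10S)-4,4,8,9-tetramethyloctal-5-en-9-yl]methyl}-1,2,4,5-tetramethoxybenzene
Conditions: LiAlH4/AlCl3 (1:3), Et2O, 0 °C → reflux
Reagents that add atoms: none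
Why: Mixed-hydride (chloroalane) deoxygenation of an α,β-unsaturated ketone proceeds by 1,2-reduction, ionisation and hydride capture of the allyl cation at the less substituted terminus C7, which should leave the trisubstituted Δ5 alkene in place as in the conversion of steroidal Δ4-3-ketones into Δ4-alkenes.

Step 12
Reactants: 19 3-{[(8S,9R,10S)-4,4,8,9-tetramethyloctal-5-en-9-yl]methyl}-1,2,4,5-tetramethoxybenzene
Product: 20 2,5-dimethoxy-3-{[(8S,9R,10S)-4,4,8,9-tetramethyloctal-5-en-9-yl]methyl}-1,4-benzoquinone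
Conditions: (NH4)2Ce(NO3)6, MeCN/H2O, 0 °C
Reagents that add atoms: water, O
Why: Oxidative demethylation of a 1,4-dimethoxyarene with (NH4)2Ce(NO3)6 gives the quinone, the arene is symmetric about its C(alkyl)–C(H) axis so that both para pairs give the same quinone, and the isolated alkene should not be attacked.

Step 13
Reactants: 20 2,5-dimethoxy-3-{[(8S,9R,10S)-4,4,8,9-tetramethyloctal-5-en-9-yl]methyl}-1,4-benzoquinone
Product: 21 2-hydroxy-5-methoxy-3-{[(8S,9R,10S)-4,4,8,9-tetramethyloctal-5-en-9-yl]methyl}-1,4-benzoquinone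
Conditions: KOH, MeOH/H2O, 25 °C; then 1 M HCl
Reagents that add atoms: potassium hydroxide, [K+].[OH-]
Why: Addition–elimination of hydroxide on the vinylogous ester should exchange selectively the methoxy group flanked by the alkyl substituent, which is twisted out of conjugation and the more ester-like, a selectivity known for 3-alkyl-2,5-dimethoxy-1,4-benzoquinones.

**Compound list**
1 | 1,2,4,5-tetramethoxybenzene | COc1cc(OC)c(OC)cc1OC | starting material
2 | (2,3,5,6-tetramethoxyphenyl)lithium (aryllithium) | [Li]c1c(OC)c(OC)cc(OC)c1OC | intermediate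
3 | (2,3,5,6-tetramethoxyphenyl)methanol | OCc1c(OC)c(OC)cc(OC)c1OC | intermediate
4 | 3-(chloromethyl)-1,2,4,5-tetramethoxybenzene | ClCc1c(OC)c(OC)cc(OC)c1OC | intermediate
5 | 3-methylpentane-2,4-dione | CC(=O)C(C)C(C)=O | starting material
6 | (Z)-3-methyl-4-oxopent-2-en-2-yl trifluoromethanesulfonate | CC(=O)/C(C)=C(/C)OS(=O)(=O)C(F)(F)F | intermediate
7 | (2,3,5,6-tetramethoxybenzyl)zinc chloride (benzylzinc chloride) | Cl[Zn]Cc1c(OC)c(OC)cc(OC)c1OC | intermediate
8 | (Z)-3,4-dimethyl-5-(2,3,5,6-tetramethoxyphenyl)pent-3-en-2-one | CC(=O)/C(C)=C(/C)Cc1c(OC)c(OC)cc(OC)c1OC | intermediate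
9 | 4,4-dimethylcyclohex-2-en-1-one | CC1(C)CCC(=O)C=C1 | starting material
10 | lithium (Z)-3,4-dimethyl-5-(2,3,5,6-tetramethoxyphenyl)penta-1,3-dien-2-olate (lithium dienolate) | [Li]OC(=C)/C(C)=C(/C)Cc1c(OC)c(OC)cc(OC)c1OC | intermediate
11 | (5S,8R,9R,10S)-4,4,8β,9β-tetramethyl-9α-(2,3,5,6-tetramethoxybenzyl)-5β-H/10β-H-decalin-1,7-dione (cis-fused 10-epi-dione) | COc1cc(OC)c(OC)c(C[C@@]2(C)[C@H]3C(=O)CCC(C)(C)[C@H]3CC(=O)[C@@H]2C)c1OC | intermediate
12 | (5S,8R,9R,10R)-4,4,8β,9β-tetramethyl-9α-(2,3,5,6-tetramethoxybenzyl)-5β-H/10α-H-decalin-1,7-dione (trans-fused) | COc1cc(OC)c(OC)c(C[C@@]2(C)[C@@H]3C(=O)CCC(C)(C)[C@H]3CC(=O)[C@@H]2C)c1OC | intermediate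
13 | 7,7-(ethylenedioxy)-4,4,8β,9β-tetramethyl-9α-(2,3,5,6-tetramethoxybenzyl)-5β-H/10α-H-decalin-1-one | COc1cc(OC)c(OC)c(C[C@@]2(C)[C@@H]3C(=O)CCC(C)(C)[C@H]3CC4(OCCO4)[C@@H]2C)c1OC | intermediate
14 | C1 hydrazone of 13 | COc1cc(OC)c(OC)c(C[C@@]2(C)[C@@H]3C(=NN)CCC(C)(C)[C@H]3CC4(OCCO4)[C@@H]2C)c1OC | intermediate
15 | 7,7-(ethylenedioxy)-4,4,8β,9β-tetramethyl-9α-(2,3,5,6-tetramethoxybenzyl)-5β-H/10α-H-decalin | COc1cc(OC)c(OC)c(C[C@@]2(C)[C@@H]3CCCC(C)(C)[C@H]3CC4(OCCO4)[C@@H]2C)c1OC | intermediate
16 | 4,4,8β,9β-tetramethyl-9α-(2,3,5,6-tetramethoxybenzyl)-5β-H/10α-H-decalin-7-one | COc1cc(OC)c(OC)c(C[C@@]2(C)[C@@H]3CCCC(C)(C)[C@H]3CC(=O)[C@@H]2C)c1OC | intermediate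
17 | 7-(trimethylsilyloxy)-4,4,8β,9β-tetramethyl-9α-(2,3,5,6-tetramethoxybenzyl)-5β-H/10α-H-octal-6-ene | COc1cc(OC)c(OC)c(C[C@@]2(C)[C@@H]3CCCC(C)(C)[C@H]3C=C(O[Si](C)(C)C)[C@@H]2C)c1OC | intermediate
18 | 4,4,8β,9β-tetramethyl-9α-(2,3,5,6-tetramethoxybenzyl)-10α-H-octal-5-en-7-one | COc1cc(OC)c(OC)c(C[C@@]2(C)[C@@H]3CCCC(C)(C)C3=CC(=O)[C@@H]2C)c1OC | intermediate
19 | 3-{[(8S,9R,10S)-4,4,8,9-tetramethyloctal-5-en-9-yl]methyl}-1,2,4,5-tetramethoxybenzene (8β,9β-dimethyl, 10α-H) | COc1cc(OC)c(OC)c(C[C@@]2(C)[C@@H]3CCCC(C)(C)C3=CC[C@@H]2C)c1OC | intermediate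
20 | 2,5-dimethoxy-3-{[(8S,9R,10S)-4,4,8,9-tetramethyloctal-5-en-9-yl]methyl}-1,4-benzoquinone | COC1=CC(=O)C(OC)=C(C[C@@]2(C)[C@@H]3CCCC(C)(C)C3=CC[C@@H]2C)C1=O | intermediate
21 | 2-hydroxy-5-methoxy-3-{[(8S,9R,10S)-4,4,8,9-tetramethyloctal-5-en-9-yl]methyl}-1,4-benzoquinone | COC1=CC(=O)C(O)=C(C[C@@]2(C)[C@@H]3CCCC(C)(C)C3=CC[C@@H]2C)C1=O | target

**Totals**
Total step count: 13. Longest linear sequence: 12 steps (steps 1, 2 and 4 to 13, from 1,2,4,5-tetramethoxybenzene).

**Steps most likely to fail**

Step 5. The first conjugate addition may show poor facial selectivity under ligand control, so that the dione forms in low enantiomeric purity; in addition, the ring closure may partly take the endo course and deliver the C9 epimer, and the C10 equilibration may stop short of the trans isomer. Fallback with known chemistry: setting out from 8 and 9, the annulation is run with LDA alone as the racemic double Michael reaction, followed by the same NaOMe equilibration, which gives 12 together with its mirror image, ent-dione F1. Ketalisation of the mixture at C7 with (2R,3R)-butane-2,3-diol (TsOH, benzene, Dean–Stark) gives two diastereomers, the (4R,5R)-dimethyldioxolane of 12 F2 and the (4R,5R)-dimethyldioxolane of the ent-dione F3, which are separated by chromatography or crystallisation. F2 is reduced under the conditions of step 7 to the C1-deoxygenated dimethyldioxolane F4, and acid hydrolysis of F4 comes back to the route at 16.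

Step 7. Hydrazone formation at the hindered C1 carbonyl may be slow, and prolonged heating in strong base may then cleave aryl methyl ethers or epimerise C10. Fallback: setting out from 13, kinetic deprotonation at C2 (KHMDS, THF, −78 °C) and trapping with PhNTf2 gives the C1 enol triflate F5. Reduction with HCO2H/Bu3N under Pd(OAc)2/PPh3 catalysis (DMF, 60 °C) gives the Δ1-alkene F6, and hydrogenation of this disubstituted alkene (H2, Pd/C, EtOAc) comes back to the route at 15.

Step 11. The allyl cation may lose a proton to give dienes, or the alkene may migrate, instead of hydride being captured at C7. Fallback: setting out from 18, ethane-1,2-dithiol and BF3·OEt2 give the C7 dithiolane F7 without moving the alkene, and desulfurisation with Raney Ni (deactivated in acetone, then EtOH, 25 °C) comes back to the route at 19.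

Further compounds
F1 | step 5 | ent-dione, (5R,8S,9S,10S)-4,4,8,9-tetramethyl-9-(2,3,5,6-tetramethoxybenzyl)decalin-1,7-dione | COc1cc(OC)c(OC)c(C[C@]2(C)[C@H]3C(=O)CCC(C)(C)[C@@H]3CC(=O)[C@H]2C)c1OC
F2 | step 5 | (4R,5R)-dimethyldioxolane of 12 at C7 | COc1cc(OC)c(OC)c(C[C@@]2(C)[C@@H]3C(=O)CCC(C)(C)[C@H]3CC4(O[C@H](C)[C@@H](C)O4)[C@@H]2C)c1OC
F3 | step 5 | (4R,5R)-dimethyldioxolane of the ent-dione at C7 | COc1cc(OC)c(OC)c(C[C@]2(C)[C@H]3C(=O)CCC(C)(C)[C@@H]3CC4(O[C@H](C)[C@@H](C)O4)[C@H]2C)c1OC
F4 | step 5 | C1-deoxygenated dimethyldioxolane from F2 | COc1cc(OC)c(OC)c(C[C@@]2(C)[C@@H]3CCCC(C)(C)[C@H]3CC4(O[C@H](C)[C@@H](C)O4)[C@@H]2C)c1OC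
F5 | step 7 | C1 enol triflate of 13 (Δ1) | COc1cc(OC)c(OC)c(C[C@@]2(C)[C@@H]3C(OS(=O)(=O)C(F)(F)F)=CCC(C)(C)[C@H]3CC4(OCCO4)[C@@H]2C)c1OC
F6 | step 7 | Δ1-alkene with C7 dioxolane | COc1cc(OC)c(OC)c(C[C@@]2(C)[C@@H]3C=CCC(C)(C)[C@H]3CC4(OCCO4)[C@@H]2C)c1OC
F7 | step 11 | C7 dithiolane of 18 | COc1cc(OC)c(OC)c(C[C@@]2(C)[C@@H]3CCCC(C)(C)C3=CC4(SCCS4)[C@@H]2C)c1OC
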